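**Plan**
- Retrosynthesis: the C2 ester and the C12 acid are cut together (acylative opening of a temporary oxolane, O–C2–C1–C11–C12), then C6–O, C4–CH3, the ring A bond C2–C3 (key step), ring B (Diels–Alder, C8a–C4a and C5–C6), and C1–C8a (conjugate addition).
- Forward: a dienyl metal adds to a menthyloxy butenolide (sets C1); the lactone is recast as a 2-methoxy-4-methylideneoxolane; a Diels–Alder reaction builds ring B; ester methylenation gives the C3=C4 enol ether.
- Key event: ionisation at C2 gives a five-membered oxocarbenium ion; the enol ether on C4a, held next to C1 through C8a, closes ring A (C1–C2–C3–C4–C4a–C8a), and both anomers converge on the cis-fused oxolane.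
- The enabling feature: C2 is an aldehyde-level carbon tied through oxygen to C12 (across C1–C11), and the C3/C4 unit sits on C4a cis to C1 on ring B.
- The oxolane is then opened at allylic C12 by the side-chain acyl iodide (ester at C2, iodide at C12, later the acid).
- Stereochemistry: C1 from the (+)-menthyl acetal; C8a/C4a from the auxiliary-controlled endo Diels–Alder; C2 from the key step; C4 from convex-face methyl addition; C6 from Luche reduction.

Key step: step 8

Remark: positions are numbered as in the target decalin (C1 bears the acrylic unit C11(=C13)–C12, C2 the ester oxygen, C4 the carbinol, C6 the acetate, C7 the methyl); α is the face of H-4a and H-8a; compound 2, Cp2Zr(H)Cl and Cp2TiMe2 are taken as purchasable.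

**Step 1**
Reactants: 1 2-methylbut-1-en-3-yne; 2 (5S)-5-(d-menthyloxy)furan-2(5H)-one
Product: 4 (4R,5S)-4-[(1E)-3-methylbuta-1,3-dien-1-yl]-5-(menthyloxy)oxolan-2-one (4,5-trans), via dienylzirconocene 3 (not isolated)
Conditions: Cp2Zr(H)Cl, THF, rt; then CuBr·SMe2 (10 mol %), 2, THF, 40 °C; aq. NH4Cl
Reagents that add atoms: none
Why: Hydrozirconation of the terminal alkyne gives the (E)-dienylzirconocene, which adds 1,4 under copper catalysis to the butenolide anti to the menthyloxy group (conjugate addition), so the acetal centre sets C1.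

**Step 2**
Reactants: 4
Product: 7 (4S,5S)-3-methylidene-4-[(1E)-3-methylbuta-1,3-dien-1-yl]-5-(menthyloxy)oxolan-2-one, via Mannich base 5 (not isolated), via ammonium iodide 6 (not isolated)
Conditions: LiN(i-Pr)2, THF, −78 °C; CH2=NMe2+ I−, −78 °C → rt; MeI, MeOH, rt; aq. NaHCO3, CH2Cl2
Reagents that add atoms: dimethyl(methylidene)ammonium iodide (C=[N+](C)C.[I-])
Why: Mannich reaction of the lactone enolate, N-methylation and mild base elimination (α-methylenation of a lactone) install C13 without touching C1.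

**Step 3**
Reactants: 7
Product: 8 methyl (3S,4E)-3-(dimethoxymethyl)-6-methyl-2-methylidenehepta-4,6-dienoate
Conditions: MeOH, camphorsulfonic acid (cat.), 3 Å molecular sieves, 45 °C
Reagents that add atoms: methanol (CO)
Why: Acid-catalysed alcoholysis of the acylal (pseudo-ester) should open the ring to the normal methyl ester and dimethyl acetal and release menthol, which differentiates C2 (aldehyde level) from C12.

**Step 4**
Reactants: 8
Product: 10 (3S)-2-methoxy-4-methylidene-3-[(1E)-3-methylbuta-1,3-dien-1-yl]oxolane (both C2 anomers), via allylic alcohol 9 (not isolated)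
Conditions: i-Bu2AlH, CH2Cl2, −78 → −20 °C; Rochelle salt; then pyridinium p-toluenesulfonate (cat.), CH2Cl2, rt
Reagents that add atoms: none
Why: 1,2-Reduction of the conjugated ester gives the allylic alcohol, and acid-catalysed transacetalisation closes the five-membered cyclic methyl acetal that later enforces the C1/C2 relationship.

**Step 5**
Reactants: 10; 11 (4S)-4-benzyl-3-(prop-2-enoyl)-1,3-oxazolidin-2-one
Product: 12 (4S)-4-benzyl-3-{[(1R,2R)-2-[(3S)-2-methoxy-4-methylideneoxolan-3-yl]-4-methylcyclohex-3-en-1-yl]carbonyl}-1,3-oxazolidin-2-one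
Conditions: Et2AlCl (1.5 equiv), CH2Cl2, −78 °C
Reagents that add atoms: none
Why: Diels–Alder reaction of the chelated s-cis acrylimide: the 1-alkyl and 3-methyl groups of the diene both direct the acyl-bearing carbon to C8a, the endo mode places the C4 carbonyl cis to C1 on ring B, and the benzyl group shields the Cα-re face, so C8a and C4a should form as R,R irrespective of the C1 centre.

**Step 6**
Reactants: 12
Product: 13 methyl (1R,2R)-2-[(3S)-2-methoxy-4-methylideneoxolan-3-yl]-4-methylcyclohex-3-ene-1-carboxylate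
Conditions: Mg(OMe)2, MeOH/THF, 0 °C
Reagents that add atoms: magnesium methoxide (C[O-].[Mg+2].[O-]C)
Why: Transesterification at the exocyclic imide carbonyl removes the auxiliary under conditions mild enough to leave C4a and the acetal unchanged.

**Step 7**
Reactants: 13
Product: 14 (3S)-2-methoxy-3-[(1S,6R)-6-(1-methoxyethenyl)-3-methylcyclohex-2-en-1-yl]-4-methylideneoxolane
Conditions: Cp2TiMe2 (3 equiv), toluene, 65 °C, dark; filtration through basic alumina
Reagents that add atoms: dimethyltitanocene (C[Ti](C)(C1C=CC=C1)C1C=CC=C1)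
Why: Carbonyl methylenation of the ester by the titanium methylidene (Petasis olefination) gives the enol ether regiospecifically at C3=C4 under non-basic conditions.

**Step 8**
Reactants: 14
Product: 16 tricyclic keto ether: 7-methyl-cis-decal-7-en-4-one with a 3-methylideneoxolane cis-fused across C1–C2 (ring O on C2, C11 on C1; H-1 and H-2 β, H-4a and H-8a α), via dimethyl ketal 15 (not isolated)
Conditions: Me3SiOTf (0.2 equiv), 2,6-di-tert-butyl-4-methylpyridine (0.3 equiv), CH2Cl2, −78 °C; then 1 M HCl, THF, 0 °C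
Reagents that add atoms: water (O)
Why: Me3SiOTf removes the exocyclic methoxy group of either anomer of 14 to give a five-membered oxocarbenium ion at C2 (ring oxygen as donor), which is attacked by C3 of the 1-methoxyethenyl group; the methoxy-stabilised cation at C4 is captured by the released MeOSiMe3 as ketal 15 with regeneration of the silyl cation, and acid work-up gives ketone 16. The closest known reaction type is the Lewis-acid-catalysed addition of enol ethers to acetals (Mukaiyama aldol-type addition to oxocarbenium ions, as in C-glycosylation of furanosyl acetals). Ring A (C1–C2–C3–C4–C4a–C8a) closes in the 6-(enol-endo)-exo-trig mode through a chair. C2 is the only new stereocentre and is set by the tether: the nucleophile hangs from C8a on C1 and can reach only the face of the planar oxolanium ring syn to C8a, which gives the cis-fused oxolane (C2–O cis to C1–C11) from both anomers. The step needs exocyclic ionisation, bond formation at C3 only and no enolisation toward C4a; these are secured by the better leaving group and donor in the acetal, by the enol ether position fixed in step 7, and by hindered-base buffering at −78 °C with immediate ketal hydrolysis.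

**Step 9**
Reactants: 17 but-2-yne-1,4-diol
Product: 18 (2E)-2-(tributylstannyl)but-2-ene-1,4-diol
Conditions: Bu3SnH, PdCl2(PPh3)2 (2 mol %), THF, rt
Reagents that add atoms: tributyltin hydride (CCCC[SnH](CCCC)CCCC)
Why: Palladium-catalysed syn-hydrostannation of the symmetrical alkyne gives the vinylstannane with the two hydroxymethyl groups cis, the geometry of the side chain.

**Step 10**
Reactants: 18
Product: 19 tributyl[(2E)-1,4-bis{[tert-butyl(diphenyl)silyl]oxy}but-2-en-2-yl]stannane
Conditions: t-BuPh2SiCl, imidazole, DMF, rt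
Reagents that add atoms: tert-butylchlorodiphenylsilane (CC(C)(C)[Si](Cl)(c1ccccc1)c1ccccc1)
Why: Standard silylation of both primary alcohols with a group expected to survive the later acyl iodide, oxidation and hydride steps.

**Step 11**
Reactants: 19
Product: 21 (2E)-4-{[tert-butyl(diphenyl)silyl]oxy}-2-({[tert-butyl(diphenyl)silyl]oxy}methyl)but-2-enoic acid, via vinyllithium 20 (not isolated)
Conditions: n-BuLi, THF, −78 °C, 10 min; CO2, −78 °C → rt; 1 M HCl
Reagents that add atoms: carbon dioxide (O=C=O)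
Why: Tin–lithium exchange and carboxylation of the vinyllithium proceed with retention of alkene geometry; the short time at −78 °C limits silyl migration or elimination.

**Step 12**
Reactants: 21
Product: 22 (2E)-4-{[tert-butyl(diphenyl)silyl]oxy}-2-({[tert-butyl(diphenyl)silyl]oxy}methyl)but-2-enoyl chloride
Conditions: 1-chloro-N,N,2-trimethylprop-1-en-1-amine, CH2Cl2, 0 °C → rt
Reagents that add atoms: 1-chloro-N,N,2-trimethylprop-1-en-1-amine (CC(C)=C(Cl)N(C)C)
Why: The α-chloroenamine converts the acid into the acid chloride under neutral conditions that spare the silyl ethers.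

**Step 13**
Reactants: 16; 22
Product: 25 keto enal: 7-methyl-cis-decal-7-en-4-one with 1α-(3-oxoprop-1-en-2-yl) and 2α-O-acyl (the bis-silylated side-chain ester), via acyl iodide 23 (not isolated), via allylic iodide 24 (not isolated)
Conditions: 22 (2 equiv), NaI (2.5 equiv), MeCN, 0 °C; add 16, 0 °C → rt, dark; then 4-methylmorpholine 4-oxide (5 equiv), rt
Reagents that add atoms: 4-methylmorpholine 4-oxide (C[N+]1([O-])CCOCC1)
Why: The acyl iodide formed in situ O-acylates the ether oxygen and iodide opens the acyloxonium ion at the primary allylic C12 (acylative ether cleavage), leaving the C2–O bond and its configuration intact; the amine oxide then converts the allylic iodide into the enal (Kornblum-type oxidation).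

**Step 14**
Reactants: 25
Product: 26 keto acid: as 25 with the 1α-substituent oxidised to 1-carboxyethenyl
Conditions: NaClO2, NaH2PO4, 2-methylbut-2-ene, t-BuOH/H2O, 0 °C → rt
Reagents that add atoms: sodium chlorite ([Na+].[O-]Cl=O)
Why: Pinnick oxidation converts the enal into the acrylic acid without affecting the ketone, the alkenes or the silyl ethers.

**Step 15**
Reactants: 26
Product: 27 hydroxy acid: as 26 with C4 now bearing 4β-OH and 4α-CH3
Conditions: MeTi(OiPr)3 (3.5 equiv), CH2Cl2, −20 °C → rt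
Reagents that add atoms: methyltitanium triisopropoxide (C[Ti](OC(C)C)(OC(C)C)OC(C)C)
Why: The organotitanium reagent adds to ketones but not to esters or the titanium carboxylate, and should attack from the convex α face (equatorial attack in the chair with C8 axial; the β face is screened by C8 or by axial C5), giving 4β-OH/4α-Me.

**Step 16**
Reactants: 27
Product: 29 enone acid: as 27 with C6 oxidised to the ketone (7-en-6-one), via allylic alcohols 28 (not isolated)
Conditions: SeO2 (0.5 equiv), t-BuOOH (3 equiv), CH2Cl2, rt; then Dess–Martin periodinane, NaHCO3, CH2Cl2, 0 °C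
Reagents that add atoms: selenium dioxide (O=[Se]=O, catalytic oxygen carrier); tert-butyl hydroperoxide (CC(C)(C)OO)
Why: The selenium dioxide ene reaction/[2,3]-shift hydroxylates the ring methylene next to the more substituted carbon (C6) of the only electron-rich alkene, and oxidation converges the epimeric alcohols on one enone.

**Step 17**
Reactants: 29
Product: 30 6β-allylic alcohol: as 29 with C6 reduced to 6β-OH
Conditions: NaBH4, CeCl3·7H2O, MeOH, −78 °C
Reagents that add atoms: none
Why: Luche 1,2-reduction should deliver hydride to C6 from the α face (axial attack syn to H-4a, the β face being screened by the C4a–C4 bond), as in the reduction of carvone to cis-carveol.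

**Step 18**
Reactants: 30
Product: 31 bis-silyl ether of the target (6β-OAc)
Conditions: Ac2O, pyridine, DMAP (cat.), CH2Cl2, 0 °C; aq. NaHCO3 work-up
Reagents that add atoms: acetic anhydride (CC(=O)OC(C)=O)
Why: Acetylation of the secondary allylic alcohol; the tertiary alcohol should not react and any mixed anhydride at the acid is hydrolysed on work-up.

**Step 19**
Reactants: 31
Product: 32 target, 2-[(1S,2S,4S,4aR,6S,8aR)-6-acetoxy-4-hydroxy-2-{[(2E)-4-hydroxy-2-(hydroxymethyl)but-2-enoyl]oxy}-4,7-dimethyl-1,2,3,4,4a,5,6,8a-octahydronaphthalen-1-yl]prop-2-enoic acid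
Conditions: HF·pyridine, pyridine/THF, 0 °C → rt
Reagents that add atoms: none
Why: Fluoride cleaves both silyl ethers under buffered conditions that spare the acetate, the enoate ester and the acrylic acid.

**Compound list**
1 | 2-methylbut-1-en-3-yne | C=C(C)C#C | starting material
2 | (5S)-5-{[(1S,2R,5S)-5-methyl-2-(propan-2-yl)cyclohexyl]oxy}furan-2(5H)-one | CC(C)[C@H]1CC[C@H](C)C[C@@H]1O[C@H]1OC(=O)C=C1 | starting material
3 | chlorobis(cyclopentadienyl)[(1E)-3-methylbuta-1,3-dien-1-yl]zirconium | C=C(C)/C=C/[Zr](Cl)(C1C=CC=C1)C1C=CC=C1 | intermediate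
4 | (4R,5S)-4-[(1E)-3-methylbuta-1,3-dien-1-yl]-5-{[(1S,2R,5S)-menthyl]oxy}oxolan-2-one | CC(C)[C@H]1CC[C@H](C)C[C@@H]1O[C@H]1OC(=O)C[C@@H]1/C=C/C(C)=C | intermediate
5 | 3-[(dimethylamino)methyl] derivative of 4 (C3 epimers) | CC(C)[C@H]1CC[C@H](C)C[C@@H]1O[C@H]1OC(=O)C(CN(C)C)[C@@H]1/C=C/C(C)=C | intermediate
6 | trimethylammonium iodide of 5 | CC(C)[C@H]1CC[C@H](C)C[C@@H]1O[C@H]1OC(=O)C(C[N+](C)(C)C)[C@@H]1/C=C/C(C)=C.[I-] | intermediate
7 | (4S,5S)-3-methylidene-4-[(1E)-3-methylbuta-1,3-dien-1-yl]-5-{[(1S,2R,5S)-menthyl]oxy}oxolan-2-one | CC(C)[C@H]1CC[C@H](C)C[C@@H]1O[C@H]1OC(=O)C(=C)[C@@H]1/C=C/C(C)=C | intermediate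
8 | methyl (3S,4E)-3-(dimethoxymethyl)-6-methyl-2-methylidenehepta-4,6-dienoate | C=C(C(=O)OC)[C@@H](C(OC)OC)/C=C/C(C)=C | intermediate
9 | (3S,4E)-3-(dimethoxymethyl)-6-methyl-2-methylidenehepta-4,6-dien-1-ol | C=C(CO)[C@@H](C(OC)OC)/C=C/C(C)=C | intermediate
10 | (3S)-2-methoxy-4-methylidene-3-[(1E)-3-methylbuta-1,3-dien-1-yl]oxolane (C2 anomers) | C=C1COC(OC)[C@H]1/C=C/C(C)=C | intermediate
11 | (4S)-4-benzyl-3-(prop-2-enoyl)-1,3-oxazolidin-2-one | C=CC(=O)N1C(=O)OC[C@@H]1Cc1ccccc1 | starting material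
12 | (4S)-4-benzyl-3-{[(1R,2R)-2-[(3S)-2-methoxy-4-methylideneoxolan-3-yl]-4-methylcyclohex-3-en-1-yl]carbonyl}-1,3-oxazolidin-2-one | C=C3COC(OC)[C@H]3[C@H]2C=C(C)CC[C@H]2C(=O)N4C(=O)OC[C@@H]4Cc5ccccc5 | intermediate
13 | methyl (1R,2R)-2-[(3S)-2-methoxy-4-methylideneoxolan-3-yl]-4-methylcyclohex-3-ene-1-carboxylate | C=C3COC(OC)[C@H]3[C@H]2C=C(C)CC[C@H]2C(=O)OC | intermediate
14 | (3S)-2-methoxy-3-[(1S,6R)-6-(1-methoxyethenyl)-3-methylcyclohex-2-en-1-yl]-4-methylideneoxolane | C=C3COC(OC)[C@H]3[C@H]2C=C(C)CC[C@H]2C(OC)=C | intermediate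
15 | 4,4-dimethyl ketal of 16 | C=C(CO3)[C@@H]1[C@H]2C=C(C)CC[C@H]2C(OC)(OC)C[C@@H]13 | intermediate
16 | tricyclic keto ether (7-methyl-cis-decal-7-en-4-one, 3-methylideneoxolane cis-fused at C1–C2, O on C2; H-1, H-2 β; H-4a, H-8a α) | C=C(CO3)[C@@H]1[C@H]2C=C(C)CC[C@H]2C(=O)C[C@@H]13 | intermediate
17 | but-2-yne-1,4-diol | OCC#CCO | starting material
18 | (2E)-2-(tributylstannyl)but-2-ene-1,4-diol | CCCC[Sn](CCCC)(CCCC)/C(=C/CO)CO | intermediate
19 | tributyl[(2E)-1,4-bis{[tert-butyl(diphenyl)silyl]oxy}but-2-en-2-yl]stannane | CCCC[Sn](CCCC)(CCCC)/C(=C/CO[Si](c1ccccc1)(c1ccccc1)C(C)(C)C)CO[Si](c1ccccc1)(c1ccccc1)C(C)(C)C | intermediate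
20 | [(2Z)-1,4-bis{[tert-butyl(diphenyl)silyl]oxy}but-2-en-2-yl]lithium | [Li]/C(=C/CO[Si](c1ccccc1)(c1ccccc1)C(C)(C)C)CO[Si](c1ccccc1)(c1ccccc1)C(C)(C)C | intermediate
21 | (2E)-4-{[tert-butyl(diphenyl)silyl]oxy}-2-({[tert-butyl(diphenyl)silyl]oxy}methyl)but-2-enoic acid | OC(=O)/C(=C/CO[Si](c1ccccc1)(c1ccccc1)C(C)(C)C)CO[Si](c1ccccc1)(c1ccccc1)C(C)(C)C | intermediate
22 | acid chloride of 21 (2E) | ClC(=O)/C(=C/CO[Si](c1ccccc1)(c1ccccc1)C(C)(C)C)CO[Si](c1ccccc1)(c1ccccc1)C(C)(C)C | intermediate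
23 | acyl iodide of 21 (2E) | IC(=O)/C(=C/CO[Si](c1ccccc1)(c1ccccc1)C(C)(C)C)CO[Si](c1ccccc1)(c1ccccc1)C(C)(C)C | intermediate
24 | allylic iodide: 7-methyl-cis-decal-7-en-4-one with 1α-(3-iodoprop-1-en-2-yl) and 2α-O-acyl (bis-silylated side chain) | C=C(CI)[C@@H]1[C@H]2C=C(C)CC[C@H]2C(=O)C[C@@H]1OC(=O)/C(=C/CO[Si](c3ccccc3)(c3ccccc3)C(C)(C)C)CO[Si](c3ccccc3)(c3ccccc3)C(C)(C)C | intermediate
25 | keto enal: as 24 with 1α-(3-oxoprop-1-en-2-yl) | C=C(C=O)[C@@H]1[C@H]2C=C(C)CC[C@H]2C(=O)C[C@@H]1OC(=O)/C(=C/CO[Si](c3ccccc3)(c3ccccc3)C(C)(C)C)CO[Si](c3ccccc3)(c3ccccc3)C(C)(C)C | intermediate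
26 | keto acid: as 25 with 1α-(1-carboxyethenyl) | C=C(C(=O)O)[C@@H]1[C@H]2C=C(C)CC[C@H]2C(=O)C[C@@H]1OC(=O)/C(=C/CO[Si](c3ccccc3)(c3ccccc3)C(C)(C)C)CO[Si](c3ccccc3)(c3ccccc3)C(C)(C)C | intermediate
27 | hydroxy acid: as 26 with 4β-OH, 4α-CH3 | C=C(C(=O)O)[C@@H]1[C@H]2C=C(C)CC[C@H]2[C@@](C)(O)C[C@@H]1OC(=O)/C(=C/CO[Si](c3ccccc3)(c3ccccc3)C(C)(C)C)CO[Si](c3ccccc3)(c3ccccc3)C(C)(C)C | intermediate
28 | 6-hydroxy derivative of 27 (C6 epimers) | C=C(C(=O)O)[C@@H]1[C@H]2C=C(C)C(O)C[C@H]2[C@@](C)(O)C[C@@H]1OC(=O)/C(=C/CO[Si](c3ccccc3)(c3ccccc3)C(C)(C)C)CO[Si](c3ccccc3)(c3ccccc3)C(C)(C)C | intermediate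
29 | 6-oxo derivative of 27 (7-en-6-one) | C=C(C(=O)O)[C@@H]1[C@H]2C=C(C)C(=O)C[C@H]2[C@@](C)(O)C[C@@H]1OC(=O)/C(=C/CO[Si](c3ccccc3)(c3ccccc3)C(C)(C)C)CO[Si](c3ccccc3)(c3ccccc3)C(C)(C)C | intermediate
30 | 6β-hydroxy derivative of 27 | C=C(C(=O)O)[C@@H]1[C@H]2C=C(C)[C@@H](O)C[C@H]2[C@@](C)(O)C[C@@H]1OC(=O)/C(=C/CO[Si](c3ccccc3)(c3ccccc3)C(C)(C)C)CO[Si](c3ccccc3)(c3ccccc3)C(C)(C)C | intermediate
31 | bis(tert-butyldiphenylsilyl) ether of the target | C=C(C(=O)O)[C@@H]1[C@H]2C=C(C)[C@@H](OC(C)=O)C[C@H]2[C@@](C)(O)C[C@@H]1OC(=O)/C(=C/CO[Si](c3ccccc3)(c3ccccc3)C(C)(C)C)CO[Si](c3ccccc3)(c3ccccc3)C(C)(C)C | intermediate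
32 | 2-[(1S,2S,4S,4aR,6S,8aR)-6-acetoxy-4-hydroxy-2-{[(2E)-4-hydroxy-2-(hydroxymethyl)but-2-enoyl]oxy}-4,7-dimethyl-1,2,3,4,4a,5,6,8a-octahydronaphthalen-1-yl]prop-2-enoic acid | C=C(C(=O)O)[C@@H]1[C@H]2C=C(C)[C@@H](OC(C)=O)C[C@H]2[C@@](C)(O)C[C@@H]1OC(=O)/C(=C/CO)CO | target

**Count**
Total steps: 19. Longest linear sequence: 15 (steps 1–8 and 13–19).

**Steps most likely to fail**

Step 13. What may go wrong: slow O-acylation of the hindered bicyclic ether by the bulky acyl iodide, loss of silyl ethers or addition of HI to the ring B alkene, and β-elimination of the new C2 ester from the β-acyloxy ketone during the amine-oxide oxidation. Fallback through the lactone oxidation level, setting out from 16: MeMgBr/CeCl3 (THF, −78 °C) should add methyl from the α face to give tertiary alcohol ether F1. CrO3·3,5-dimethylpyrazole oxidises the allylic O–CH2 group to α-methylene lactone F2, and i-Bu2AlH reduces it to triol F3. t-BuMe2SiCl/imidazole silylates the primary allylic hydroxyl to give silyl ether F4. Acid 21 is joined at the C2 hydroxyl by Yamaguchi esterification (2,4,6-trichlorobenzoyl chloride, Et3N, DMAP) to give ester F5. HF·pyridine at 0 °C removes the dimethylsilyl group selectively to give allylic alcohol F6, MnO2 gives enal F7, and NaClO2/NaH2PO4 oxidation of F7 comes back to the route at 27.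

Step 8. What may go wrong: protonation or hydrolysis of the acid-labile enol ether before it cyclises, endocyclic cleavage of the acetal, or epimerisation at C4a through the C4 oxocarbenium ion. Fallback with a ketone-derived silyl enol ether and a stoichiometric Lewis acid, setting out from 13: i-PrMgCl/MeNH(OMe)·HCl gives Weinreb amide F8, and MeMgBr gives methyl ketone F9. LiN(i-Pr)2/Me3SiCl at −78 °C gives the kinetic silyl enol ether F10. BF3·OEt2 (1.2 equiv, CH2Cl2, −78 °C) closes ring A by a Mukaiyama aldol-type addition to the same cyclic oxocarbenium ion and comes back to the route at 16.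

Step 5. What may go wrong: ionisation of the cyclic acetal by Et2AlCl, and erosion of facial selectivity because the C1 centre and the auxiliary are not obviously matched. Fallback with catalyst control and a milder Lewis acid, setting out from 10: 3-acryloyl-1,3-oxazolidin-2-one with [Cu((R,R)-t-Bu-box)](SbF6)2 (10 mol %, CH2Cl2, −20 °C; the enantiomer expected to direct the diene to the Cα-si face) gives imide F11. Mg(OMe)2 in MeOH converts F11 into 13, where the route is rejoined.

**Further compounds**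
F1 | step 13 | tertiary alcohol ether (16 with 4β-OH, 4α-CH3) | C=C(CO3)[C@@H]1[C@H]2C=C(C)CC[C@H]2[C@@](C)(O)C[C@@H]13
F2 | step 13 | α-methylene lactone (F1 with C12 as lactone carbonyl) | C=C(C(=O)O3)[C@@H]1[C@H]2C=C(C)CC[C@H]2[C@@](C)(O)C[C@@H]13
F3 | step 13 | triol (2α-OH, 4β-OH, 1α-(3-hydroxyprop-1-en-2-yl)) | C=C(CO)[C@@H]1[C@H]2C=C(C)CC[C@H]2[C@@](C)(O)C[C@@H]1O
F4 | step 13 | primary tert-butyldimethylsilyl ether of F3 | C=C(CO[Si](C)(C)C(C)(C)C)[C@@H]1[C@H]2C=C(C)CC[C@H]2[C@@](C)(O)C[C@@H]1O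
F5 | step 13 | C2 ester of F4 with acid 21 | C=C(CO[Si](C)(C)C(C)(C)C)[C@@H]1[C@H]2C=C(C)CC[C@H]2[C@@](C)(O)C[C@@H]1OC(=O)/C(=C/CO[Si](c3ccccc3)(c3ccccc3)C(C)(C)C)CO[Si](c3ccccc3)(c3ccccc3)C(C)(C)C
F6 | step 13 | allylic alcohol (F5 without the dimethylsilyl group) | C=C(CO)[C@@H]1[C@H]2C=C(C)CC[C@H]2[C@@](C)(O)C[C@@H]1OC(=O)/C(=C/CO[Si](c3ccccc3)(c3ccccc3)C(C)(C)C)CO[Si](c3ccccc3)(c3ccccc3)C(C)(C)C
F7 | step 13 | enal (aldehyde of F6) | C=C(C=O)[C@@H]1[C@H]2C=C(C)CC[C@H]2[C@@](C)(O)C[C@@H]1OC(=O)/C(=C/CO[Si](c3ccccc3)(c3ccccc3)C(C)(C)C)CO[Si](c3ccccc3)(c3ccccc3)C(C)(C)C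
F8 | step 8 | N-methoxy-N-methylamide corresponding to ester 13 | C=C3COC(OC)[C@H]3[C@H]2C=C(C)CC[C@H]2C(=O)N(C)OC
F9 | step 8 | methyl ketone corresponding to ester 13 | C=C3COC(OC)[C@H]3[C@H]2C=C(C)CC[C@H]2C(C)=O
F10 | step 8 | trimethylsilyl enol ether of F9 (C3=C4) | C=C3COC(OC)[C@H]3[C@H]2C=C(C)CC[C@H]2C(O[Si](C)(C)C)=C
F11 | step 5 | 3-acyl-1,3-oxazolidin-2-one analogue of 12 (no benzyl group) | C=C3COC(OC)[C@H]3[C@H]2C=C(C)CC[C@H]2C(=O)N4CCOC4=O
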